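## Retrosynthetic overview

1. Both tertiary carbinols (C7–OH of the perhydro-1-benzoxepine, C5–OH of the decalin) are unmasked last by Markovnikov hydration of two exocyclic methylidene groups, with oxygen entering on the open face of each ring.
2. Key disconnection: the cyclohexane ring of the benzoxepane is grown from a cyclopentanone, not closed. The enabling feature is that C6 of this ring, the CH carrying the two-carbon tether, lies between the quaternary C5a and the carbinol carbon C7 (ketone oxidation level). C6 is therefore excised, with the whole decalin half attached, as a carbenoid carbon that inserts into the C5a–C(=O) bond of a trans-fused oxepane–cyclopentanone.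
3. Left fragment: 2-methylcyclopentane-1,3-dione, Michael/Wittig side chain, CBS desymmetrisation, Mitsunobu inversion, Shi epoxidation, 7-endo epoxide opening (oxepane).
4. Right fragment: ring B is bought (4,4-dimethylcyclohexenone); ring A is added by an enantioselective endo Diels–Alder reaction with a 1-substituted 2-silyloxydiene, which sets C1, C8a and C4a; the enol ether becomes the vinylic methyl group.
5. Ring order: ring B, then ring A (cis-decalin); cyclopentane, then oxepane, then cyclohexane (ring enlargement that also joins the fragments).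

Key step: step 18

Remark on locants: perhydro-1-benzoxepine O1, C2 (Me2), C3 (OH), C5a (Me), C6 (tether), C7 (Me, OH), C9a; decalin as octahydronaphthalene with C1 (tether), C2 (Me), C5 (Me, OH), C8 (Me2). Several descriptors change along the route only because CIP priorities change (for example C5a is R in 20 and 21, S from 26 on).

Assumption: the facial sense of the oxazaborolidinium-catalysed cycloaddition (step 4) is taken from the usual binding model (enone held through C=O and the α-C–H contact, diene adding to the unshielded face); should the antipode form, the (R)-catalyst would be used.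

## Route

Step 1
Reactants: 1 4-chlorobutanoyl chloride
Product: 2 4-chloro-N-methoxy-N-methylbutanamide
Conditions: MeNHOMe·HCl, pyridine, CH2Cl2, 0 °C to rt
Reagents that add atoms: N,O-dimethylhydroxylamine hydrochloride, CNOC.Cl
Why: Acylation of the hydroxylamine by the acid chloride (Weinreb amide formation) should proceed cleanly at 0 °C, where the primary alkyl chloride is inert.

Step 2
Reactants: 2 4-chloro-N-methoxy-N-methylbutanamide
Product: 3 6-chlorohex-1-en-3-one
Conditions: CH2=CHMgBr, THF, −20 °C to 0 °C; inverse quench into cold 1 M HCl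
Reagents that add atoms: vinylmagnesium bromide, C=C[Mg]Br
Why: Weinreb ketone synthesis, in which the N-methoxy-N-methylamide ensures single addition of the Grignard reagent and the acidic quench keeps the released amine from adding to the vinyl ketone.

Step 3
Reactants: 3 6-chlorohex-1-en-3-one
Product: 4 tert-butyl{[(3Z)-6-chlorohexa-1,3-dien-3-yl]oxy}dimethylsilane
Conditions: TBSOTf, Et3N, CH2Cl2, −78 °C to 0 °C
Reagents that add atoms: tert-butyldimethylsilyl trifluoromethanesulfonate, CC(C)(C)[Si](C)(C)OS(=O)(=O)C(F)(F)F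
Why: Soft enolisation (silyl triflate/amine) at the only enolisable α-position should give the 2-silyloxydiene, mainly as the Z enol ether with the chain outside the diene, the only isomer that can reach the s-cis conformation needed in step 4.

Step 4
Reactants: 4 tert-butyl{[(3Z)-6-chlorohexa-1,3-dien-3-yl]oxy}dimethylsilane; 5 4,4-dimethylcyclohex-2-en-1-one
Product: 6 (4aR,5S,8aS)-6-[(tert-butyldimethylsilyl)oxy]-5-(2-chloroethyl)-4,4-dimethyl-3,4,4a,5,8,8a-hexahydronaphthalen-1(2H)-one
Conditions: (S)-3,3-diphenyl-1-(o-tolyl)tetrahydro-1H,3H-pyrrolo[1,2-c][1,3,2]oxazaborole (20 mol%) activated by AlBr3 (16 mol%), CH2Cl2, −40 °C to −20 °C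
Reagents that add atoms: none
Why: Enantioselective Diels–Alder reaction under chiral oxazaborolidinium catalysis: the 2-silyloxy group makes the chain-bearing diene terminus the nucleophilic one, so it bonds to the enone β-carbon next to CMe2; the cyclic dienophile gives the cis ring fusion; endo approach of the Z dienol ether places the three new hydrogens all cis; and the catalyst-bound enone is attacked on its unshielded face, which sets the absolute configuration.

Step 5
Reactants: 6 the Diels–Alder adduct
Product: 7 tert-butyl{[(1S,4aS,8aS)-1-(2-chloroethyl)-8,8-dimethyl-5-methylidene-1,4,4a,5,6,7,8,8a-octahydronaphthalen-2-yl]oxy}dimethylsilane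
Conditions: Cp2TiMe2, toluene, 70 °C, dark
Reagents that add atoms: dimethyltitanocene (Cp2TiMe2), C[Ti](C)(C1C=CC=C1)C1C=CC=C1
Why: Petasis methylenation is non-basic, so the ketone should be converted into the exocyclic alkene without epimerising the adjacent ring-fusion centre and without touching the silyl enol ether.

Step 6
Reactants: 7 the silyl enol ether
Product: 8 (1S,4aS,8aS)-1-(2-chloroethyl)-8,8-dimethyl-5-methylidene-1,4,4a,5,6,7,8,8a-octahydronaphthalen-2-yl trifluoromethanesulfonate
Conditions: CsF, PhNTf2, DME, rt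
Reagents that add atoms: N-phenylbis(trifluoromethanesulfonimide), FC(F)(F)S(=O)(=O)N(c1ccccc1)S(=O)(=O)C(F)(F)F
Why: Fluoride-induced exchange of the silyl enol ether for the enol triflate (O-sulfonylation at the former O–Si site) should keep the double bond at C2=C3 and leave C1 untouched.

Step 7
Reactants: 8 the enol triflate
Product: 9 (1S,4aS,8aS)-1-(2-chloroethyl)-2,8,8-trimethyl-5-methylidene-1,4,4a,5,6,7,8,8a-octahydronaphthalene
Conditions: MeMgBr, Fe(acac)3 (5 mol%), THF/NMP, −30 °C to 0 °C
Reagents that add atoms: methylmagnesium bromide, C[Mg]Br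
Why: Iron-catalysed Kumada-type cross-coupling of the alkenyl triflate with the methyl Grignard reagent should install the ring A methyl group, the primary alkyl chloride and the 1,1-disubstituted alkene being inert.

Step 8
Reactants: 9 the chloride
Product: 10 (1S,4aS,8aS)-1-(2-iodoethyl)-2,8,8-trimethyl-5-methylidene-1,4,4a,5,6,7,8,8a-octahydronaphthalene
Conditions: NaI, acetone, reflux
Reagents that add atoms: sodium iodide, [Na+].[I-]
Why: Finkelstein halide exchange (SN2) should give the more reactive primary iodide.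

Step 9
Reactants: 10 the iodide
Product: 11 (1S,4aS,8aS)-1-(3,3-dibromopropyl)-2,8,8-trimethyl-5-methylidene-1,4,4a,5,6,7,8,8a-octahydronaphthalene
Conditions: CH2Br2, LiN(i-Pr)2, THF/Et2O, −100 °C; then 10, HMPA, −100 °C to −50 °C
Reagents that add atoms: dibromomethane, BrCBr
Why: SN2 alkylation of dibromomethyllithium by the primary iodide should give the 1,1-dibromoalkane, whose CHBr2 carbon is the future C6 of the benzoxepane.

Step 10
Reactants: 12 2-methylcyclopentane-1,3-dione; 13 acrolein
Product: 14 3-(1-methyl-2,5-dioxocyclopentyl)propanal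
Conditions: H2O, rt
Reagents that add atoms: none
Why: Michael addition of the acidic cyclic 1,3-dione to acrolein in water should create the quaternary carbon, still prochiral at this stage.

Step 11
Reactants: 14 3-(1-methyl-2,5-dioxocyclopentyl)propanal
Product: 15 2-methyl-2-(4-methylpent-3-en-1-yl)cyclopentane-1,3-dione
Conditions: i-PrPPh3I, n-BuLi, THF, 0 °C; then 14, −78 °C to 0 °C
Reagents that add atoms: isopropyltriphenylphosphonium iodide, CC(C)[P+](c1ccccc1)(c1ccccc1)c1ccccc1.[I-]
Why: Wittig olefination with the non-stabilised isopropylidene ylide should occur at the aldehyde in preference to the two hindered ring ketones at low temperature.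

Step 12
Reactants: 15 2-methyl-2-(4-methylpent-3-en-1-yl)cyclopentane-1,3-dione
Product: 16 (2R,3R)-3-hydroxy-2-methyl-2-(4-methylpent-3-en-1-yl)cyclopentan-1-one
Conditions: (S)-2-methyl-CBS-oxazaborolidine (20 mol%), catecholborane, toluene, −78 °C
Reagents that add atoms: none
Why: CBS reduction desymmetrises the dione: the (S)-catalyst should give the (R)-carbinol, and hydride attack anti to the larger substituent of the quaternary carbon places OH cis to the chain, which fixes the quaternary centre as R.

Step 13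
Reactants: 16 the cis-ketol
Product: 17 (1S,2R)-2-methyl-2-(4-methylpent-3-en-1-yl)-3-oxocyclopentyl 4-nitrobenzoate
Conditions: 4-nitrobenzoic acid, PPh3, DIAD, toluene, 0 °C to 40 °C
Reagents that add atoms: 4-nitrobenzoic acid, OC(=O)c1ccc(cc1)[N+](=O)[O-]
Why: Mitsunobu reaction: SN2 displacement of the activated alcohol by the acidic carboxylate inverts the carbinol centre, so oxygen ends trans to the chain and cis to methyl, as is known for cyclopentanols next to a quaternary carbon.

Step 14
Reactants: 17 the 4-nitrobenzoate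
Product: 18 (2R,3S)-3-hydroxy-2-methyl-2-(4-methylpent-3-en-1-yl)cyclopentan-1-one
Conditions: K2CO3 (0.3 equiv), MeOH, 0 °C
Reagents that add atoms: none
Why: Methanolysis (transesterification) of the activated ester frees the alcohol with retention under conditions too mild for retro-aldol cleavage.

Step 15
Reactants: 18 the trans-ketol
Product: 19 (2R,3S)-2-{2-[(2S)-3,3-dimethyloxiran-2-yl]ethyl}-3-hydroxy-2-methylcyclopentan-1-one
Conditions: 1,2:4,5-di-O-isopropylidene-β-L-erythro-2,3-hexodiulo-2,6-pyranose (enantiomer of the D-fructose-derived Shi ketone, 30 mol%), KHSO5 (as 2KHSO5·KHSO4·K2SO4), K2CO3, Bu4NHSO4, MeCN/(MeO)2CH2/aq. Na2B4O7 buffer, 0 °C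
Reagents that add atoms: potassium peroxymonosulfate, [K+].OOS(=O)(=O)[O-]
Why: Shi asymmetric epoxidation of the trisubstituted alkene, the chiral dioxirane setting the (S)-epoxide centre by reagent control, independent of the remote ring stereocentres.

Step 16
Reactants: 19 the epoxy ketol
Product: 20 (3S,5aR,8aS)-3-hydroxy-2,2,5a-trimethyloctahydro-6H-cyclopenta[b]oxepin-6-one
Conditions: CSA (10 mol%), CH2Cl2, 0 °C
Reagents that add atoms: none
Why: Acid-catalysed 7-endo epoxide opening: the ring hydroxyl attacks the tertiary epoxide carbon (Markovnikov, SN1-like) with retention at the secondary carbinol carbon, and the trans disposition of OH and tether disfavours the 6-exo mode, so the trans-fused oxepane should result.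

Step 17
Reactants: 20 the bicyclic hydroxy ketone
Product: 21 (3S,5aR,8aS)-3-[(tert-butyldimethylsilyl)oxy]-2,2,5a-trimethyloctahydro-6H-cyclopenta[b]oxepin-6-one
Conditions: TBSOTf, 2,6-lutidine, CH2Cl2, −78 °C
Reagents that add atoms: tert-butyldimethylsilyl trifluoromethanesulfonate, CC(C)(C)[Si](C)(C)OS(=O)(=O)C(F)(F)F
Why: Silylation of the hindered secondary alcohol with the silyl triflate at low temperature, where the ketone is not enol-silylated.

Step 18
Reactants: 11 the gem-dibromide; 21 the bicyclic cyclopentanone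
Product: 26 (3S,5aS,6S,9aS)-3-[(tert-butyldimethylsilyl)oxy]-2,2,5a-trimethyl-6-{2-[(1S,4aS,8aS)-2,8,8-trimethyl-5-methylidene-1,4,4a,5,6,7,8,8a-octahydronaphthalen-1-yl]ethyl}octahydro-1-benzoxepin-7(2H)-one, via dibromoalkyllithium 22 (not isolated), via lithium alkoxide adduct 23 (not isolated), via β-oxido carbenoid 24 (not isolated), via lithium enolate 25 (not isolated)
Conditions: 11, LiN(i-Pr)2, THF/Et2O, −100 °C; 21, −100 °C to −78 °C; n-BuLi, −95 °C to 0 °C; AcOH, −78 °C
Reagents that add atoms: none
Why: LiN(i-Pr)2 deprotonates the CHBr2 carbon of 11 to the dibromoalkyllithium 22, which adds to the cyclopentanone carbonyl of 21 anti to the angular methyl group to give alkoxide 23; Br/Li exchange with n-BuLi then gives the β-oxido carbenoid 24, whose ring C–C bond shifts to the electron-poor carbenoid carbon with loss of LiBr, giving the ring-enlarged lithium enolate 25 regiospecifically. The closest known reaction type is the β-oxido carbenoid one-carbon ring enlargement of cycloalkanones with lithiated 1,1-dibromoalkanes, the carbenoid counterpart of the Tiffeneau–Demjanov rearrangement. No ring is closed by cyclisation: the six-membered carbocycle arises from the five-membered one by 1,2-shift of the C5a–C(=O) bond, and the inserted carbon, which carries the whole decalin half, becomes C6 between C5a and the carbonyl carbon C7. The one new stereocentre, C6, is set when 25 is protonated at low temperature: the proton should add axially on the enolate face anti to the axial C5a methyl group, leaving the tether equatorial, which is also the arrangement preferred at equilibrium. The step needs carbonyl addition in preference to enolisation (low basicity of the carbenoid at −100 °C) and migration of the quaternary C5a in preference to the ring CH2 (pinacol-like shift in which the more substituted α-carbon migrates, the sense known for 2-alkylcycloalkanones).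

Step 19
Reactants: 26 the ring-enlarged ketone
Product: 27 tert-butyldimethyl{[(3S,5aS,6R,9aS)-2,2,5a-trimethyl-7-methylidene-6-{2-[(1S,4aS,8aS)-2,8,8-trimethyl-5-methylidene-1,4,4a,5,6,7,8,8a-octahydronaphthalen-1-yl]ethyl}decahydro-1-benzoxepin-3-yl]oxy}silane
Conditions: Cp2TiMe2, toluene, 75 °C, dark
Reagents that add atoms: dimethyltitanocene (Cp2TiMe2), C[Ti](C)(C1C=CC=C1)C1C=CC=C1
Why: Petasis methylenation of the hindered ketone is non-basic, so the α-stereocentre C6 should not be epimerised.

Step 20
Reactants: 27 the silyl ether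
Product: 28 (3S,5aS,6R,9aS)-2,2,5a-trimethyl-7-methylidene-6-{2-[(1S,4aS,8aS)-2,8,8-trimethyl-5-methylidene-1,4,4a,5,6,7,8,8a-octahydronaphthalen-1-yl]ethyl}decahydro-1-benzoxepin-3-ol
Conditions: Bu4NF, THF, 45 °C
Reagents that add atoms: none
Why: Fluoride-mediated desilylation should free the secondary alcohol without affecting the three alkenes.

Step 21
Reactants: 28 the triene alcohol
Product: 29 (3S,5aS,6S,7S,9aS)-6-{2-[(1S,4aS,5S,8aR)-5-hydroxy-2,5,8,8-tetramethyl-1,4,4a,5,6,7,8,8a-octahydronaphthalen-1-yl]ethyl}-2,2,5a,7-tetramethyldecahydro-1-benzoxepine-3,7-diol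
Conditions: Mn(dpm)3 (20 mol%), PhSiH3, O2 (1 atm), i-PrOH/CH2Cl2, 0 °C
Reagents that add atoms: dioxygen, O=O
Why: Double Mukaiyama hydration (hydrogen atom transfer, then O2 capture of the tertiary radicals): the two 1,1-disubstituted alkenes should react faster than the trisubstituted ring A alkene, and oxygen should approach each radical on its open face (equatorial and anti to the axial C5a methyl at C7; convex face of the cis-decalin at C5), which sets both carbinol centres.

## Compound list

1 | 4-chlorobutanoyl chloride | ClCCCC(Cl)=O | starting material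
2 | 4-chloro-N-methoxy-N-methylbutanamide | CON(C)C(=O)CCCCl | intermediate
3 | 6-chlorohex-1-en-3-one | C=CC(=O)CCCCl | intermediate
4 | tert-butyl{[(3Z)-6-chlorohexa-1,3-dien-3-yl]oxy}dimethylsilane | C=C/C(O[Si](C)(C)C(C)(C)C)=C/CCCl | intermediate
5 | 4,4-dimethylcyclohex-2-en-1-one | CC1(C)CCC(=O)C=C1 | starting material
6 | (4aR,5S,8aS)-6-[(tert-butyldimethylsilyl)oxy]-5-(2-chloroethyl)-4,4-dimethyl-3,4,4a,5,8,8a-hexahydronaphthalen-1(2H)-one | CC(C)(C)[Si](C)(C)OC1=CC[C@H]2[C@@H]([C@@H]1CCCl)C(C)(C)CCC2=O | intermediate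
7 | tert-butyl{[(1S,4aS,8aS)-1-(2-chloroethyl)-8,8-dimethyl-5-methylidene-1,4,4a,5,6,7,8,8a-octahydronaphthalen-2-yl]oxy}dimethylsilane | CC(C)(C)[Si](C)(C)OC1=CC[C@H]2[C@@H]([C@@H]1CCCl)C(C)(C)CCC2=C | intermediate
8 | (1S,4aS,8aS)-1-(2-chloroethyl)-8,8-dimethyl-5-methylidene-1,4,4a,5,6,7,8,8a-octahydronaphthalen-2-yl trifluoromethanesulfonate | FC(F)(F)S(=O)(=O)OC1=CC[C@H]2[C@@H]([C@@H]1CCCl)C(C)(C)CCC2=C | intermediate
9 | (1S,4aS,8aS)-1-(2-chloroethyl)-2,8,8-trimethyl-5-methylidene-1,4,4a,5,6,7,8,8a-octahydronaphthalene | CC1=CC[C@H]2[C@@H]([C@@H]1CCCl)C(C)(C)CCC2=C | intermediate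
10 | (1S,4aS,8aS)-1-(2-iodoethyl)-2,8,8-trimethyl-5-methylidene-1,4,4a,5,6,7,8,8a-octahydronaphthalene | CC1=CC[C@H]2[C@@H]([C@@H]1CCI)C(C)(C)CCC2=C | intermediate
11 | (1S,4aS,8aS)-1-(3,3-dibromopropyl)-2,8,8-trimethyl-5-methylidene-1,4,4a,5,6,7,8,8a-octahydronaphthalene | CC1=CC[C@H]2[C@@H]([C@@H]1CCC(Br)Br)C(C)(C)CCC2=C | intermediate
12 | 2-methylcyclopentane-1,3-dione | CC1C(=O)CCC1=O | starting material
13 | acrolein | C=CC=O | starting material
14 | 3-(1-methyl-2,5-dioxocyclopentyl)propanal | CC1(CCC=O)C(=O)CCC1=O | intermediate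
15 | 2-methyl-2-(4-methylpent-3-en-1-yl)cyclopentane-1,3-dione | CC(C)=CCCC1(C)C(=O)CCC1=O | intermediate
16 | (2R,3R)-3-hydroxy-2-methyl-2-(4-methylpent-3-en-1-yl)cyclopentan-1-one | C[C@@]1(CCC=C(C)C)[C@H](O)CCC1=O | intermediate
17 | (1S,2R)-2-methyl-2-(4-methylpent-3-en-1-yl)-3-oxocyclopentyl 4-nitrobenzoate | C[C@@]1(CCC=C(C)C)[C@@H](OC(=O)c2ccc(cc2)[N+](=O)[O-])CCC1=O | intermediate
18 | (2R,3S)-3-hydroxy-2-methyl-2-(4-methylpent-3-en-1-yl)cyclopentan-1-one | C[C@@]1(CCC=C(C)C)[C@@H](O)CCC1=O | intermediate
19 | (2R,3S)-2-{2-[(2S)-3,3-dimethyloxiran-2-yl]ethyl}-3-hydroxy-2-methylcyclopentan-1-one | C[C@@]1(CC[C@@H]2OC2(C)C)[C@@H](O)CCC1=O | intermediate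
20 | (3S,5aR,8aS)-3-hydroxy-2,2,5a-trimethyloctahydro-6H-cyclopenta[b]oxepin-6-one (trans-fused) | C[C@@]12CC[C@H](O)C(C)(C)O[C@H]1CCC2=O | intermediate
21 | (3S,5aR,8aS)-3-[(tert-butyldimethylsilyl)oxy]-2,2,5a-trimethyloctahydro-6H-cyclopenta[b]oxepin-6-one | C[C@@]12CC[C@H](O[Si](C)(C)C(C)(C)C)C(C)(C)O[C@H]1CCC2=O | intermediate
22 | {1,1-dibromo-3-[(1S,4aS,8aS)-2,8,8-trimethyl-5-methylidene-1,4,4a,5,6,7,8,8a-octahydronaphthalen-1-yl]propyl}lithium | CC1=CC[C@H]2[C@@H]([C@@H]1CCC([Li])(Br)Br)C(C)(C)CCC2=C | intermediate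
23 | lithium (3S,5aR,6R,8aS)-3-[(tert-butyldimethylsilyl)oxy]-6-{1,1-dibromo-3-[(1S,4aS,8aS)-decalinyl]propyl}-2,2,5a-trimethyloctahydro-2H-cyclopenta[b]oxepin-6-olate (decalinyl as in 22) | CC1=CC[C@H]2[C@@H]([C@@H]1CCC(Br)(Br)[C@@]1([O-])CC[C@@H]3OC(C)(C)[C@@H](O[Si](C)(C)C(C)(C)C)CC[C@@]13C)C(C)(C)CCC2=C.[Li+] | intermediate
24 | β-oxido carbenoid: 23 with one bromine of the CBr2 carbon exchanged for lithium (configuration at that carbon undefined) | CC1=CC[C@H]2[C@@H]([C@@H]1CCC([Li])(Br)[C@@]1([O-])CC[C@@H]3OC(C)(C)[C@@H](O[Si](C)(C)C(C)(C)C)CC[C@@]13C)C(C)(C)CCC2=C.[Li+] | intermediate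
25 | lithium (3S,5aS,9aS)-3-[(tert-butyldimethylsilyl)oxy]-2,2,5a-trimethyl-6-{2-[(1S,4aS,8aS)-decalinyl]ethyl}-2,3,4,5,5a,8,9,9a-octahydro-1-benzoxepin-7-olate (C6=C7 enolate) | CC1=CC[C@H]2[C@@H]([C@@H]1CCC1=C([O-])CC[C@@H]3OC(C)(C)[C@@H](O[Si](C)(C)C(C)(C)C)CC[C@@]13C)C(C)(C)CCC2=C.[Li+] | intermediate
26 | (3S,5aS,6S,9aS)-3-[(tert-butyldimethylsilyl)oxy]-2,2,5a-trimethyl-6-{2-[(1S,4aS,8aS)-2,8,8-trimethyl-5-methylidene-1,4,4a,5,6,7,8,8a-octahydronaphthalen-1-yl]ethyl}octahydro-1-benzoxepin-7(2H)-one | CC1=CC[C@H]2[C@@H]([C@@H]1CC[C@H]1[C@]3(C)CC[C@H](O[Si](C)(C)C(C)(C)C)C(C)(C)O[C@H]3CCC1=O)C(C)(C)CCC2=C | intermediate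
27 | tert-butyldimethyl{[(3S,5aS,6R,9aS)-2,2,5a-trimethyl-7-methylidene-6-{2-[(1S,4aS,8aS)-2,8,8-trimethyl-5-methylidene-1,4,4a,5,6,7,8,8a-octahydronaphthalen-1-yl]ethyl}decahydro-1-benzoxepin-3-yl]oxy}silane | CC1=CC[C@H]2[C@@H]([C@@H]1CC[C@H]1[C@]3(C)CC[C@H](O[Si](C)(C)C(C)(C)C)C(C)(C)O[C@H]3CCC1=C)C(C)(C)CCC2=C | intermediate
28 | (3S,5aS,6R,9aS)-2,2,5a-trimethyl-7-methylidene-6-{2-[(1S,4aS,8aS)-2,8,8-trimethyl-5-methylidene-1,4,4a,5,6,7,8,8a-octahydronaphthalen-1-yl]ethyl}decahydro-1-benzoxepin-3-ol | CC1=CC[C@H]2[C@@H]([C@@H]1CC[C@H]1[C@]3(C)CC[C@H](O)C(C)(C)O[C@H]3CCC1=C)C(C)(C)CCC2=C | intermediate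
29 | (3S,5aS,6S,7S,9aS)-6-{2-[(1S,4aS,5S,8aR)-5-hydroxy-2,5,8,8-tetramethyl-1,4,4a,5,6,7,8,8a-octahydronaphthalen-1-yl]ethyl}-2,2,5a,7-tetramethyldecahydro-1-benzoxepine-3,7-diol | CC1=CC[C@H]2[C@@H]([C@@H]1CC[C@H]1[C@]3(C)CC[C@H](O)C(C)(C)O[C@H]3CC[C@]1(C)O)C(C)(C)CC[C@]2(C)O | target

## Step count and risks

Total step count: 21. Longest linear sequence: 13 steps (steps 1 to 9, then 18 to 21).

Steps most likely to fail:

Step 18. What may go wrong: the fully substituted carbenoid carbon fails to add to the hindered α-quaternary carbonyl (enolisation instead), or the ring CH2 migrates in place of the quaternary carbon. Fallback: the union is made by a selenium-based semipinacol ring enlargement, which uses a less hindered secondary carbanion and a cationic 1,2-shift. It sets out from iodide 10: alkylation of metallated bis(methylseleno)methane ((MeSe)2CH2, KN(i-Pr)2, THF, −78 °C) gives the selenoacetal F1. Selenium–lithium exchange with n-BuLi (THF, −78 °C) gives the α-selenoalkyllithium F2, which adds to ketone 21 to give the β-hydroxy selenide F3. Activation of selenium with AgBF4 on Al2O3 (CH2Cl2, rt) should then trigger migration of the quaternary carbon, and the route is rejoined at ketone 26.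

Step 4. What may go wrong: slow cycloaddition at the neopentyl-type β-carbon with decomposition of the silyl dienol ether, or low facial selectivity. Fallback: diene 4 and enone 5 are combined under the mixed Lewis acid AlBr3/AlMe3 (toluene/CH2Cl2, 0 °C), conditions suited to hindered silyloxydiene/enone pairs. This gives adduct 6 as a racemate, that is together with its antipode F4. The antipodes are separated by preparative chromatography on a chiral stationary phase, and 6 re-enters the route at step 5.

Step 21. What may go wrong: over-hydration at the ring A double bond, or poor facial selectivity in the radical oxygenation. Fallback: from triene 28 the two methylidene groups are hydrated by ionic oxymercuration–demercuration (Hg(OAc)2, THF/H2O, rt; then NaBH4, aq. NaOH), in which 1,1-disubstituted alkenes react much faster than trisubstituted ring alkenes and water opens each mercurinium ion at the tertiary carbon from the open face. The bis(acetoxymercurio) diol F5 is reduced in the same flask, and the route is rejoined at target 29.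

## Further compounds

F1 | step 18 | (1S,4aS,8aS)-1-[3,3-bis(methylselanyl)propyl]-2,8,8-trimethyl-5-methylidene-1,4,4a,5,6,7,8,8a-octahydronaphthalene | CC1=CC[C@H]2[C@@H]([C@@H]1CCC([Se]C)[Se]C)C(C)(C)CCC2=C
F2 | step 18 | {1-(methylselanyl)-3-[(1S,4aS,8aS)-2,8,8-trimethyl-5-methylidene-1,4,4a,5,6,7,8,8a-octahydronaphthalen-1-yl]propyl}lithium | CC1=CC[C@H]2[C@@H]([C@@H]1CCC([Li])[Se]C)C(C)(C)CCC2=C
F3 | step 18 | (3S,5aR,6R,8aS)-3-[(tert-butyldimethylsilyl)oxy]-2,2,5a-trimethyl-6-{1-(methylselanyl)-3-[(1S,4aS,8aS)-2,8,8-trimethyl-5-methylidene-1,4,4a,5,6,7,8,8a-octahydronaphthalen-1-yl]propyl}octahydro-2H-cyclopenta[b]oxepin-6-ol (both epimers at the selenium-bearing carbon) | CC1=CC[C@H]2[C@@H]([C@@H]1CCC([Se]C)[C@@]1(O)CC[C@@H]3OC(C)(C)[C@@H](O[Si](C)(C)C(C)(C)C)CC[C@@]13C)C(C)(C)CCC2=C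
F4 | step 4 | (4aS,5R,8aR)-6-[(tert-butyldimethylsilyl)oxy]-5-(2-chloroethyl)-4,4-dimethyl-3,4,4a,5,8,8a-hexahydronaphthalen-1(2H)-one (antipode of 6) | CC(C)(C)[Si](C)(C)OC1=CC[C@@H]2[C@H]([C@H]1CCCl)C(C)(C)CCC2=O
F5 | step 21 | bis-organomercurial of the target, in which the methyl group on each tertiary carbinol carbon (C7 of the benzoxepane, C5 of the decalin) is a CH2HgOAc group | CC1=CC[C@H]2[C@@H]([C@@H]1CC[C@H]1[C@]3(C)CC[C@H](O)C(C)(C)O[C@H]3CC[C@]1(C[Hg]OC(C)=O)O)C(C)(C)CC[C@]2(C[Hg]OC(C)=O)O
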